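**Retrosynthetic overview**

1. The target is 7-allyl-6-hydroxy-5-methoxy-3-methyl-2-(3,4,5-trimethoxyphenyl)benzofuran (benzene ring A, furan ring B, trimethoxyphenyl ring C). The plan rests on C2 of ring B: it is bonded to both C3 and O1 and carries only ring C, so it can enter as one benzylic ylide carbon that is a nucleophile toward C3 and then an electrophile toward O1.
2. Last disconnection: the C7–allyl bond, by aromatic Claisen rearrangement of the C6 O-allyl ether (C5 carries OMe, so only C7 can accept the allyl group). Until then the allyl ether protects the C6 phenol and keeps an ArCH2CH=CH2 methylene away from the oxidant.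
3. Before that: C2=C3 by DDQ dehydrogenation of a trans-2,3-dihydrobenzofuran.
4. Key disconnection: C2–C3 and O1–C2 by [4+1] annulation of an o-quinone methide (ring A with exocyclic C3, released from a 2-(1-tosylethyl)phenol) with the ylide of a 3,4,5-trimethoxybenzylsulfonium salt. Ring B is the only ring formed; rings A and C are bought.
5. Precursors: the sulfone from 2,4-dihydroxy-5-methoxybenzaldehyde (O4-allylation, MeMgBr, sulfinic acid); the sulfonium salt from 3,4,5-trimethoxybenzyl alcohol (PBr3, Me2S).

Key step: step 6

Remark: 2,4-dihydroxy-5-methoxybenzaldehyde is assumed to be a purchasable catalogue compound; all chiral intermediates are racemic and the target has no stereocentre.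

**Route**

Step 1
Reactants: 1 2,4-dihydroxy-5-methoxybenzaldehyde; 2 allyl bromide
Product: 3 4-(allyloxy)-2-hydroxy-5-methoxybenzaldehyde
Conditions: allyl bromide (1.05 equiv), KHCO3 (1.5 equiv), DMF, 40 °C
Reagents that add atoms: allyl bromide (compound 2), C=CCBr
Why: Williamson ether synthesis: the C4 hydroxyl, para to the formyl group, is the more acidic one and is the one deprotonated by hydrogencarbonate, while the C2 hydroxyl is held in a hydrogen bond to the aldehyde, so mono-allylation at O4 is expected.

Step 2
Reactants: 3 4-(allyloxy)-2-hydroxy-5-methoxybenzaldehyde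
Product: 4 racemic 5-(allyloxy)-2-(1-hydroxyethyl)-4-methoxyphenol
Conditions: MeMgBr (2.5 equiv), THF, 0 °C to rt; aq. NH4Cl work-up; used crude
Reagents that add atoms: methylmagnesium bromide, C[Mg]Br
Why: Grignard addition to an aldehyde: the first equivalent deprotonates the phenol and the second adds to the formyl group; the carbinol centre forms without control (racemic), which does not matter because it becomes the planar methide carbon in step 6.

Step 3
Reactants: 4 racemic 5-(allyloxy)-2-(1-hydroxyethyl)-4-methoxyphenol
Product: 5 racemic 5-(allyloxy)-4-methoxy-2-[1-(4-methylphenylsulfonyl)ethyl]phenol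
Conditions: p-toluenesulfinic acid (1.5 equiv), CH2Cl2, 0 °C to rt
Reagents that add atoms: p-toluenesulfinic acid, Cc1ccc(S(=O)O)cc1
Why: Acid-promoted dehydrative substitution (SN1 type) of an o-hydroxybenzylic alcohol: the benzylic carbon, activated by the ortho hydroxyl and the para allyloxy group, ionises under the sulfinic acid and is captured at sulfur to give the sulfone (racemic).

Step 4
Reactants: 6 3,4,5-trimethoxybenzyl alcohol
Product: 7 3,4,5-trimethoxybenzyl bromide
Conditions: PBr3 (0.4 equiv), CH2Cl2, 0 °C
Reagents that add atoms: phosphorus tribromide, BrP(Br)Br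
Why: Standard conversion of a primary benzylic alcohol into the bromide with PBr3 (phosphite ester formation, then SN2 displacement by bromide).

Step 5
Reactants: 7 3,4,5-trimethoxybenzyl bromide
Product: 8 dimethyl(3,4,5-trimethoxybenzyl)sulfonium bromide
Conditions: Me2S (3 equiv), acetone, rt; salt collected by filtration
Reagents that add atoms: dimethyl sulfide, CSC
Why: SN2 alkylation of dimethyl sulfide by the benzylic bromide (sulfonium salt formation), driven by precipitation of the salt.

Step 6
Reactants: 5 racemic 5-(allyloxy)-4-methoxy-2-[1-(4-methylphenylsulfonyl)ethyl]phenol; 8 dimethyl(3,4,5-trimethoxybenzyl)sulfonium bromide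
Product: 12 racemic trans-6-(allyloxy)-5-methoxy-3-methyl-2-(3,4,5-trimethoxyphenyl)-2,3-dihydrobenzofuran (2R,3R enantiomer drawn), via o-quinone methide 9 (not isolated), via sulfonium ylide 10 (not isolated), via phenoxide betaine 11 (not isolated)
Conditions: 8 (1.5 equiv), Cs2CO3 (3 equiv), MeCN, 0 °C to rt
Reagents that add atoms: none
Why: Cs2CO3 deprotonates phenol 5, whose phenoxide expels p-toluenesulfinate to give o-quinone methide 9, and also deprotonates salt 8 to the benzylic ylide 10; the ylide carbon (the future C2) adds to the exocyclic methide carbon (C3), which restores ring A as the phenoxide of betaine 11. The phenoxide oxygen then displaces dimethyl sulfide from C2 in a 5-exo-tet SN2 closure of furan ring B, the only ring formed, so one carbon serves as carbanion toward C3 and as alkylating centre toward O1. The closest known reaction type is the base-mediated formal [4+1] annulation of 2-(1-sulfonylalkyl)phenols with sulfur ylides to trans-2,3-dihydrobenzofurans, applied here with a semi-stabilised benzylic ylide. Both new stereocentres (C2 and C3) are set under substrate control in the closure: the betaine that places ring C and the C3 methyl group on opposite faces of the forming ring closes fastest, so the trans isomer is expected, as a racemate. The step needs conjugate addition before any O-benzylation of the phenoxide by 8 and before the methide tautomerises to a vinylphenol: the exocyclic carbon is the only position of 9 where attack regains aromaticity, the para allyloxy group makes sulfinate loss fast, and the ylide is kept in excess. The trans or cis outcome has no bearing on the target, since both centres are removed in step 7.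

Step 7
Reactants: 12 racemic trans-6-(allyloxy)-5-methoxy-3-methyl-2-(3,4,5-trimethoxyphenyl)-2,3-dihydrobenzofuran
Product: 13 6-(allyloxy)-5-methoxy-3-methyl-2-(3,4,5-trimethoxyphenyl)benzofuran
Conditions: DDQ (1.2 equiv), dry 1,4-dioxane, 80 °C
Reagents that add atoms: none
Why: DDQ dehydrogenation: hydride abstraction from C2 or C3 gives a cation stabilised by O1, ring C or the C6 oxygen, and proton loss aromatises ring B, the standard conversion of 2-aryl-3-methyl-2,3-dihydrobenzofurans into benzofurans; the O-allyl ether offers no doubly activated C–H, and both stereocentres are removed.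

Step 8
Reactants: 13 6-(allyloxy)-5-methoxy-3-methyl-2-(3,4,5-trimethoxyphenyl)benzofuran
Product: 15 7-allyl-6-hydroxy-5-methoxy-3-methyl-2-(3,4,5-trimethoxyphenyl)benzofuran (target), via cyclohexadienone 14 (not isolated)
Conditions: N,N-diethylaniline, 200 °C, sealed tube, argon
Reagents that add atoms: none
Why: Aromatic Claisen rearrangement: the [3,3] shift is productive only at C7 because the other ortho carbon (C5) carries OMe, and tautomerisation of dienone 14 restores ring A and frees the C6 phenol; no stereocentre remains.

**Compound list**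

1 | 2,4-dihydroxy-5-methoxybenzaldehyde | COc1cc(C=O)c(O)cc1O | starting material
2 | allyl bromide | C=CCBr | starting material
3 | 4-(allyloxy)-2-hydroxy-5-methoxybenzaldehyde | COc1cc(C=O)c(O)cc1OCC=C | intermediate
4 | racemic 5-(allyloxy)-2-(1-hydroxyethyl)-4-methoxyphenol | COc1cc(C(C)O)c(O)cc1OCC=C | intermediate
5 | racemic 5-(allyloxy)-4-methoxy-2-[1-(4-methylphenylsulfonyl)ethyl]phenol | COc1cc(C(C)S(=O)(=O)c2ccc(C)cc2)c(O)cc1OCC=C | intermediate
6 | 3,4,5-trimethoxybenzyl alcohol | COc1cc(CO)cc(OC)c1OC | starting material
7 | 3,4,5-trimethoxybenzyl bromide | COc1cc(CBr)cc(OC)c1OC | intermediate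
8 | dimethyl(3,4,5-trimethoxybenzyl)sulfonium bromide | C[S+](C)Cc1cc(OC)c(OC)c(OC)c1.[Br-] | intermediate
9 | (6E)-3-(allyloxy)-6-ethylidene-4-methoxycyclohexa-2,4-dien-1-one (o-quinone methide, E geometry assumed, not isolated) | C/C=C1\C=C(OC)C(OCC=C)=CC1=O | intermediate
10 | dimethylsulfonium (3,4,5-trimethoxyphenyl)methylide (not isolated) | C[S+](C)[CH-]c1cc(OC)c(OC)c(OC)c1 | intermediate
11 | {(1S,2R)-2-[4-(allyloxy)-5-methoxy-2-oxidophenyl]-1-(3,4,5-trimethoxyphenyl)propyl}dimethylsulfonium (betaine, racemic, enantiomer leading to the drawn 12, not isolated) | C[S+](C)[C@H](c1cc(OC)c(OC)c(OC)c1)[C@H](C)c1cc(OC)c(OCC=C)cc1[O-] | intermediate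
12 | racemic trans-6-(allyloxy)-5-methoxy-3-methyl-2-(3,4,5-trimethoxyphenyl)-2,3-dihydrobenzofuran, (2R,3R) drawn | C[C@@H]1c2cc(OC)c(OCC=C)cc2O[C@H]1c1cc(OC)c(OC)c(OC)c1 | intermediate
13 | 6-(allyloxy)-5-methoxy-3-methyl-2-(3,4,5-trimethoxyphenyl)benzofuran | Cc1c(-c2cc(OC)c(OC)c(OC)c2)oc2cc(OCC=C)c(OC)cc12 | intermediate
14 | racemic 7-allyl-5-methoxy-3-methyl-2-(3,4,5-trimethoxyphenyl)benzofuran-6(7H)-one (not isolated) | C=CCC1C(=O)C(OC)=CC2=C1OC(=C2C)c1cc(OC)c(OC)c(OC)c1 | intermediate
15 | 7-allyl-6-hydroxy-5-methoxy-3-methyl-2-(3,4,5-trimethoxyphenyl)benzofuran | C=CCc1c(O)c(OC)cc2c(C)c(-c3cc(OC)c(OC)c(OC)c3)oc12 | target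

**Step count**

Total steps: 8. Longest linear sequence: 6 (steps 1, 2, 3, 6, 7, 8).

**Steps most likely to fail**

Step 6. The methyl-substituted quinone methide 9 may tautomerise to a 2-vinylphenol or oligomerise faster than the ylide captures it. The phenoxide of 5 may also be O-benzylated by salt 8 before it loses sulfinate, and carbonate may form the ylide too slowly. The fallback sets out from 4 and comes back at 13, so it also bypasses step 7. Heating 4 with Ph3P·HBr in MeCN should give racemic {1-[4-(allyloxy)-2-hydroxy-5-methoxyphenyl]ethyl}triphenylphosphonium bromide F1. With 3,4,5-trimethoxybenzoyl chloride and Et3N in hot toluene the phenol is acylated to {1-[4-(allyloxy)-5-methoxy-2-(3,4,5-trimethoxybenzoyloxy)phenyl]ethyl}triphenylphosphonium bromide F2 (not isolated). Deprotonation of F2 at the benzylic carbon gives the ylide, which closes onto the ester carbonyl in an intramolecular Wittig reaction and should deliver 13 directly. C2 then enters as an acyl carbon and C2=C3 is made as an olefin, so neither a quinone methide nor a dehydrogenation is needed.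

Step 7. Hydride abstraction may not stop at the benzofuran: the C3 methyl group or the electron-rich rings may be oxidised further, or conversion may stall with the quinone tied up in charge-transfer complexes. The fallback sets out from 5 and comes back at 13; it delivers C2 at the ketone oxidation level, so no oxidant is needed.
- 2-(3,4,5-Trimethoxyphenyl)-1,3-dithiane F3 is made from 3,4,5-trimethoxybenzaldehyde, propane-1,3-dithiol and BF3·OEt2.
- n-BuLi (THF, −78 °C) converts it into 2-lithio-2-(3,4,5-trimethoxyphenyl)-1,3-dithiane F4.
- Two equivalents are added to 5: the first deprotonates the phenol and so releases 9, the second adds to the methide carbon. This should give racemic 5-(allyloxy)-4-methoxy-2-{1-[2-(3,4,5-trimethoxyphenyl)-1,3-dithian-2-yl]ethyl}phenol F5.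
- Alkylative hydrolysis (MeI, CaCO3, aqueous MeCN) should unmask racemic 2-[4-(allyloxy)-2-hydroxy-5-methoxyphenyl]-1-(3,4,5-trimethoxyphenyl)propan-1-one F6.
- Catalytic p-toluenesulfonic acid in warm toluene should cyclodehydrate F6 to 13.

Step 3. The benzylic cation from 4 may be captured by a second molecule of 4 or its vinylphenol tautomer (self-condensation) faster than by sulfinate, and sulfone 5 may re-ionise during purification. The fallback sets out from 4 and comes back at 12; it replaces the sulfone by a fluoride-triggered precursor that is made without acid.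
- Phenol-selective silylation (t-BuMe2SiCl, Et3N, CH2Cl2, 0 °C) should give racemic 1-[4-(allyloxy)-2-(tert-butyldimethylsilyloxy)-5-methoxyphenyl]ethanol F7.
- Acetylation (Ac2O, Et3N, 4-(dimethylamino)pyridine) should give racemic 1-[4-(allyloxy)-2-(tert-butyldimethylsilyloxy)-5-methoxyphenyl]ethyl acetate F8.
- Ylide 10 is pre-formed from 8 with LiN(SiMe3)2 in THF at −78 °C, F8 is added, and Bu4NF removes the silyl group. The phenoxide expels acetate to give 9, which the ylide takes up through 11 to give 12.

**Further compounds**

F1 | step 6 | racemic {1-[4-(allyloxy)-2-hydroxy-5-methoxyphenyl]ethyl}triphenylphosphonium bromide | COc1cc(C(C)[P+](c2ccccc2)(c2ccccc2)c2ccccc2)c(O)cc1OCC=C.[Br-]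
F2 | step 6 | racemic {1-[4-(allyloxy)-5-methoxy-2-(3,4,5-trimethoxybenzoyloxy)phenyl]ethyl}triphenylphosphonium bromide | COc1cc(C(C)[P+](c2ccccc2)(c2ccccc2)c2ccccc2)c(OC(=O)c2cc(OC)c(OC)c(OC)c2)cc1OCC=C.[Br-]
F3 | step 7 | 2-(3,4,5-trimethoxyphenyl)-1,3-dithiane | COc1cc(C2SCCCS2)cc(OC)c1OC
F4 | step 7 | 2-lithio-2-(3,4,5-trimethoxyphenyl)-1,3-dithiane | [Li]C1(c2cc(OC)c(OC)c(OC)c2)SCCCS1
F5 | step 7 | racemic 5-(allyloxy)-4-methoxy-2-{1-[2-(3,4,5-trimethoxyphenyl)-1,3-dithian-2-yl]ethyl}phenol | COc1cc(C(C)C2(c3cc(OC)c(OC)c(OC)c3)SCCCS2)c(O)cc1OCC=C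
F6 | step 7 | racemic 2-[4-(allyloxy)-2-hydroxy-5-methoxyphenyl]-1-(3,4,5-trimethoxyphenyl)propan-1-one | COc1cc(C(C)C(=O)c2cc(OC)c(OC)c(OC)c2)c(O)cc1OCC=C
F7 | step 3 | racemic 1-[4-(allyloxy)-2-(tert-butyldimethylsilyloxy)-5-methoxyphenyl]ethanol | COc1cc(C(C)O)c(O[Si](C)(C)C(C)(C)C)cc1OCC=C
F8 | step 3 | racemic 1-[4-(allyloxy)-2-(tert-butyldimethylsilyloxy)-5-methoxyphenyl]ethyl acetate | COc1cc(C(C)OC(C)=O)c(O[Si](C)(C)C(C)(C)C)cc1OCC=C
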